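**Strategy.** Ring A of the flavanone carries 3-methylbut-2-enyl groups at C6 and C8, each ortho to an oxygen: C8 is flanked by the pyranone oxygen O1 and the 7-hydroxyl, and C6 adjoins the 7-hydroxyl on its other side. Both C–CH2 bonds are therefore traced back to O-bound 1,1-dimethylallyl groups on 2,4-dihydroxyacetophenone. Heating the bis(tertiary allyl) ether 4, which has no free chelated 2-hydroxyl to draw the O4 unit toward C3, should trigger two aromatic Claisen shifts in one operation (O2 to C3, O4 to C5, acetophenone numbering). This gives the 3,5-diprenyl ketone 8 with no ring formed. Ring C and the C2 stereocentre then come from a 2'-hydroxychalcone by catalyst-controlled oxa-Michael closure.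

Key step: step 3

Remark (assumption): in step 3 the 2-O ether is taken to migrate first (either order converges on 8), and step 6 is written for the thiourea pseudoenantiomer that gives the (2S) series.

**Step 1**
Reactants: 1 2,4-dihydroxyacetophenone; 2 3-chloro-3-methylbut-1-yne
Product: 3 1-[2,4-bis(2-methylbut-3-yn-2-yloxy)phenyl]ethanone
Conditions: 2 (3 equiv), DBU (3.2 equiv), CuCl2·2H2O (1 mol%), MeCN, 0 °C to rt
Reagents that add atoms: none
Why: Copper-catalysed propargylic substitution, the established route to aryl 1,1-dimethylpropargyl ethers: the chloride ionises through a copper acetylide to a copper allenylidene that the phenoxide attacks at the tertiary carbon, and the amidine base is strong enough to break the hydrogen bond of the 2-hydroxyl so that both oxygens are etherified by excess 2.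

**Step 2**
Reactants: 3 1-[2,4-bis(2-methylbut-3-yn-2-yloxy)phenyl]ethanone
Product: 4 1-[2,4-bis(2-methylbut-3-en-2-yloxy)phenyl]ethanone
Conditions: H2 (1 atm), Pd/CaCO3 poisoned with Pb(OAc)2 (Lindlar catalyst), quinoline, EtOAc, rt; stopped after 2 equiv H2; concentrated below 30 °C
Reagents that add atoms: none
Why: Lindlar semihydrogenation delivers one equivalent of hydrogen to each terminal alkyne on the lead- and quinoline-poisoned palladium surface and stops at the alkene, while the aryl ketone and the C–O bonds are left alone; the heat-sensitive product is used crude.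

**Step 3**
Reactants: 4 1-[2,4-bis(2-methylbut-3-en-2-yloxy)phenyl]ethanone
Product: 8 1-[2,4-dihydroxy-3,5-bis(3-methylbut-2-enyl)phenyl]ethanone, via first ortho-dienone 5 (not isolated), via mono-Claisen phenol 6 (not isolated), via second ortho-dienone 7 (not isolated)
Conditions: PhNEt2 (degassed), 135 °C, Ar, sealed tube; then cold 1 M HCl wash
Reagents that add atoms: none
Why: Each O–C(CH3)2–CH=CH2 unit should undergo a concerted, chair-like [3,3]-sigmatropic shift in which the terminal CH2 bonds to the ortho ring carbon as the O–C bond breaks, giving an ortho-cyclohexadienone (5, then 7) that enolises to the phenol (6, then 8); the allylic transposition turns the tertiary ether into the linear 3-methylbut-2-enyl chain. This is the aromatic Claisen rearrangement of aryl 1,1-dimethylallyl ethers, run twice on one ring in the manner of the known double rearrangement of resorcinol-derived bis(allyl) ethers. No ring is closed and no lasting stereocentre is created, since the sp3 ring carbons of 5 and 7 are lost on enolisation. The selectivity needed is O2 to C3 and O4 to C5: the O2 unit has only C3 open because C1 carries the acetyl group, and once C3 is filled the O4 unit can end only at C5, a shift onto the substituted C3 giving a dienone that cannot enolise and reverts. Should the O4 unit move first, the absence of a hydrogen-bonded 2-hydroxyl, the meta-alkoxy group and the bulk of the neighbouring tertiary ether all direct it to C5, so both orders converge on 8. The amine solvent buffers traces of acid so that ionic loss of isoprene and chroman formation stay behind the pericyclic pathway.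

**Step 4**
Reactants: 8 1-[2,4-dihydroxy-3,5-bis(3-methylbut-2-enyl)phenyl]ethanone
Product: 9 1-[2-hydroxy-4-(methoxymethoxy)-3,5-bis(3-methylbut-2-enyl)phenyl]ethanone
Conditions: MOMCl (1.2 equiv), iPr2NEt, CH2Cl2, 0 °C to rt
Reagents that add atoms: chloromethyl methyl ether (MOMCl), COCCl
Why: Chemoselective Williamson-type O-alkylation: the C4 hydroxyl, although flanked by two prenyl groups, is free, whereas the C2 hydroxyl is held in a six-membered hydrogen bond to the acetyl oxygen and does not react with the small electrophile under a mild amine base.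

**Step 5**
Reactants: 9 1-[2-hydroxy-4-(methoxymethoxy)-3,5-bis(3-methylbut-2-enyl)phenyl]ethanone; 10 4-methoxybenzaldehyde
Product: 11 (E)-1-[2-hydroxy-4-(methoxymethoxy)-3,5-bis(3-methylbut-2-enyl)phenyl]-3-(4-methoxyphenyl)prop-2-en-1-one
Conditions: KOH (50% aq), EtOH, 0 °C to rt
Reagents that add atoms: none
Why: Claisen–Schmidt condensation (crossed aldol addition, then E1cB dehydration) between the methyl ketone enolate and the non-enolisable aldehyde gives the conjugated (E)-enone, the methoxymethyl ether and the prenyl groups being stable to hydroxide; the chalcone is purified free of any racemic flavanone before the next step.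

**Step 6**
Reactants: 11 (E)-1-[2-hydroxy-4-(methoxymethoxy)-3,5-bis(3-methylbut-2-enyl)phenyl]-3-(4-methoxyphenyl)prop-2-en-1-one
Product: 12 (2S)-7-(methoxymethoxy)-2-(4-methoxyphenyl)-6,8-bis(3-methylbut-2-enyl)-2,3-dihydrochromen-4-one
Conditions: [3,5-bis(trifluoromethyl)phenyl]thiourea of 9-amino-9-deoxy-epi-quinidine or -epi-quinine (10 mol%, the pseudoenantiomer that delivers the (2S) product), toluene, 0 °C; filtered through silica as soon as conversion levels off
Reagents that add atoms: none
Why: Enantioselective intramolecular oxa-Michael addition (6-endo-trig) under bifunctional cinchona-thiourea catalysis, a known way to close 2'-hydroxychalcones to flavanones: the thiourea hydrogen-bonds the enone carbonyl while the quinuclidine nitrogen deprotonates the 2'-hydroxyl, and the chiral pocket should deliver the phenoxide to the Si face of C-β, which sets C2 as (S) under catalyst control, low temperature and prompt removal of the base limiting ring re-opening.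

**Step 7**
Reactants: 12 (2S)-7-(methoxymethoxy)-2-(4-methoxyphenyl)-6,8-bis(3-methylbut-2-enyl)-2,3-dihydrochromen-4-one
Product: 13 (2S)-7-hydroxy-2-(4-methoxyphenyl)-6,8-bis(3-methylbut-2-enyl)-2,3-dihydrochromen-4-one (the target flavanone)
Conditions: HCl (1.25 M in MeOH), MeOH, rt to 40 °C
Reagents that add atoms: none
Why: Acid-catalysed acetal exchange removes the methoxymethyl group as dimethoxymethane under conditions mild enough that the prenyl groups should not cyclise onto the freed 7-hydroxyl and that C2, which epimerises only through base-induced ring opening, keeps its configuration.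

**Compound list**

1 | 2,4-dihydroxyacetophenone | CC(=O)c1ccc(O)cc1O | starting material
2 | 3-chloro-3-methylbut-1-yne | CC(C)(Cl)C#C | starting material
3 | 1-[2,4-bis(2-methylbut-3-yn-2-yloxy)phenyl]ethanone | CC(=O)c1ccc(OC(C)(C)C#C)cc1OC(C)(C)C#C | intermediate
4 | 1-[2,4-bis(2-methylbut-3-en-2-yloxy)phenyl]ethanone | CC(=O)c1ccc(OC(C)(C)C=C)cc1OC(C)(C)C=C | intermediate
5 | 2-acetyl-6-(3-methylbut-2-enyl)-5-(2-methylbut-3-en-2-yloxy)cyclohexa-2,4-dien-1-one (racemic, transient) | CC(=O)C1=CC=C(OC(C)(C)C=C)C(CC=C(C)C)C1=O | intermediate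
6 | 1-[2-hydroxy-3-(3-methylbut-2-enyl)-4-(2-methylbut-3-en-2-yloxy)phenyl]ethanone | CC(=O)c1ccc(OC(C)(C)C=C)c(CC=C(C)C)c1O | intermediate
7 | 4-acetyl-3-hydroxy-2,6-bis(3-methylbut-2-enyl)cyclohexa-2,4-dien-1-one (racemic, transient) | CC(=O)C1=CC(CC=C(C)C)C(=O)C(CC=C(C)C)=C1O | intermediate
8 | 1-[2,4-dihydroxy-3,5-bis(3-methylbut-2-enyl)phenyl]ethanone | CC(=O)c1cc(CC=C(C)C)c(O)c(CC=C(C)C)c1O | intermediate
9 | 1-[2-hydroxy-4-(methoxymethoxy)-3,5-bis(3-methylbut-2-enyl)phenyl]ethanone | CC(=O)c1cc(CC=C(C)C)c(OCOC)c(CC=C(C)C)c1O | intermediate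
10 | 4-methoxybenzaldehyde | COc1ccc(C=O)cc1 | starting material
11 | (E)-1-[2-hydroxy-4-(methoxymethoxy)-3,5-bis(3-methylbut-2-enyl)phenyl]-3-(4-methoxyphenyl)prop-2-en-1-one | COCOc1c(CC=C(C)C)cc(C(=O)/C=C/c2ccc(OC)cc2)c(O)c1CC=C(C)C | intermediate
12 | (2S)-7-(methoxymethoxy)-2-(4-methoxyphenyl)-6,8-bis(3-methylbut-2-enyl)-2,3-dihydrochromen-4-one | COc1ccc([C@@H]2CC(=O)c3cc(CC=C(C)C)c(OCOC)c(CC=C(C)C)c3O2)cc1 | intermediate
13 | (2S)-7-hydroxy-2-(4-methoxyphenyl)-6,8-bis(3-methylbut-2-enyl)-2,3-dihydrochromen-4-one (the target flavanone) | COc1ccc([C@@H]2CC(=O)c3cc(CC=C(C)C)c(O)c(CC=C(C)C)c3O2)cc1 | target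

**Total steps:** 7. **Longest linear sequence:** 7 steps (1 → 3 → 4 → 8 → 9 → 11 → 12 → 13); compounds 2 and 10 are purchased.

**Steps most likely to fail**

1. Step 3 (key step). The tertiary allyl ethers may ionise and lose isoprene instead of rearranging, the ether next to the acetyl group being the most strained. The O4 unit may also migrate toward C3 before the O2 unit has moved, which strands the second group. The fallback sets out from compound 1 and comes back at compound 6, running the two shifts one at a time so that each has a single outcome. Compound 1 is etherified only at the free 4-hydroxyl with 2 (1.1 equiv, DBU, CuCl2·2H2O cat., MeCN, 0 °C) to give 1-[2-hydroxy-4-(2-methylbut-3-yn-2-yloxy)phenyl]ethanone F1. Semihydrogenation (H2, Pd/CaCO3 poisoned with Pb(OAc)2, quinoline) gives 1-[2-hydroxy-4-(2-methylbut-3-en-2-yloxy)phenyl]ethanone F2. Its Claisen rearrangement (PhNEt2, 130 °C) should be steered to C3 by the hydrogen-bonded 2-hydroxyl, giving 1-[2,4-dihydroxy-3-(3-methylbut-2-enyl)phenyl]ethanone F3. A second etherification of the 4-hydroxyl with 2 under the same conditions gives 1-[2-hydroxy-3-(3-methylbut-2-enyl)-4-(2-methylbut-3-yn-2-yloxy)phenyl]ethanone F4. Semihydrogenation of F4 over the same poisoned palladium catalyst gives compound 6, which on heating has only C5 open and should give 8.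

2. Step 6. The ring closure is an equilibrium, so repeated opening and re-closing through the chalcone can erode enantiopurity, and addition to the electron-rich 4-methoxyphenyl enone may be slow. The fallback sets out from compound 11 and comes back at compound 12, replacing asymmetric closure by kinetic resolution. Chalcone 11 is closed without induction (NaOAc, EtOH, reflux) to racemic 7-(methoxymethoxy)-2-(4-methoxyphenyl)-6,8-bis(3-methylbut-2-enyl)-2,3-dihydrochromen-4-one F5. F5 is then subjected to asymmetric transfer hydrogenation (RuCl[(R,R)-TsDPEN](p-cymene) cat., HCO2H/Et3N, EtOAc, rt, stopped near half conversion). The (2R) antipode should be reduced to the cis alcohol (2R,4R)-7-(methoxymethoxy)-2-(4-methoxyphenyl)-6,8-bis(3-methylbut-2-enyl)-3,4-dihydro-2H-chromen-4-ol F6, leaving the (2S) ketone 12, which is separated by chromatography. The mirror-image catalyst is available if the sense of discrimination is opposite.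

3. Step 1. Etherification of the hydrogen-bonded 2-hydroxyl may stall at the mono-ether while the tertiary chloride is consumed by elimination. The fallback sets out from compound 2 and comes back at compound 4, building both ethers on a resorcinol with no carbonyl to tie up a hydroxyl. 4-Bromobenzene-1,3-diol F7 (purchased) is bis-etherified with 2 (DBU, CuCl2·2H2O cat., MeCN, 0 °C) to 1-bromo-2,4-bis(2-methylbut-3-yn-2-yloxy)benzene F8. Semihydrogenation (H2, Pd/CaCO3 poisoned with Pb(OAc)2, quinoline) gives 1-bromo-2,4-bis(2-methylbut-3-en-2-yloxy)benzene F9. Bromine–lithium exchange (n-BuLi, THF, −78 °C), addition of N-methoxy-N-methylacetamide and a cold water quench install the acetyl group and give 4.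

**Further compounds**

F1 | step 3 | 1-[2-hydroxy-4-(2-methylbut-3-yn-2-yloxy)phenyl]ethanone | CC(=O)c1ccc(OC(C)(C)C#C)cc1O
F2 | step 3 | 1-[2-hydroxy-4-(2-methylbut-3-en-2-yloxy)phenyl]ethanone | CC(=O)c1ccc(OC(C)(C)C=C)cc1O
F3 | step 3 | 1-[2,4-dihydroxy-3-(3-methylbut-2-enyl)phenyl]ethanone | CC(=O)c1ccc(O)c(CC=C(C)C)c1O
F4 | step 3 | 1-[2-hydroxy-3-(3-methylbut-2-enyl)-4-(2-methylbut-3-yn-2-yloxy)phenyl]ethanone | CC(=O)c1ccc(OC(C)(C)C#C)c(CC=C(C)C)c1O
F5 | step 6 | racemic 7-(methoxymethoxy)-2-(4-methoxyphenyl)-6,8-bis(3-methylbut-2-enyl)-2,3-dihydrochromen-4-one | COc1ccc(C2CC(=O)c3cc(CC=C(C)C)c(OCOC)c(CC=C(C)C)c3O2)cc1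
F6 | step 6 | (2R,4R)-7-(methoxymethoxy)-2-(4-methoxyphenyl)-6,8-bis(3-methylbut-2-enyl)-3,4-dihydro-2H-chromen-4-ol | COc1ccc([C@H]2C[C@@H](O)c3cc(CC=C(C)C)c(OCOC)c(CC=C(C)C)c3O2)cc1
F7 | step 1 | 4-bromobenzene-1,3-diol (purchased) | Oc1ccc(Br)c(O)c1
F8 | step 1 | 1-bromo-2,4-bis(2-methylbut-3-yn-2-yloxy)benzene | Brc1ccc(OC(C)(C)C#C)cc1OC(C)(C)C#C
F9 | step 1 | 1-bromo-2,4-bis(2-methylbut-3-en-2-yloxy)benzene | Brc1ccc(OC(C)(C)C=C)cc1OC(C)(C)C=C
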